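## Remarks

- **Numbering and face labels.** Briarane numbering is used for every compound, including those that hold only part of the skeleton. β means the face of the C15 methyl group, α the opposite face. TBS = tert-butyldimethylsilyl.
- **Assumption.** The (R)-binaphtholate titanium catalyst of step 4 is taken to deliver the diene to the quinone face that gives 8; if its sense is the reverse, the (S)-ligand is used with no other change.
- **Structure check.** Precursor 22 and ketone 25 were compared with 37 centre by centre: C1, C2, C9, C10 and C13 agree and no stereodescriptor needed correction. Only the protecting groups differ (three TBS ethers).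

## Structural features

Compound 37 is a six–ten fused carbobicycle (ring A: C1, C10–C14; ten-membered ring: C1–C10) with a γ-lactone (O–C19–C17) fused across C7–C8. Ring A carries the exocyclic C11=C20 methylene and an equatorial 13α-acetate, and the ring fusion is trans (C15 methyl β on quaternary C1, H10 α). The ten-membered ring holds a cross-conjugated diene, (3E)-C3=C4 joined to exocyclic C5=C16, and an unbroken run of seven stereocentres C6–C7–C8–C9–C10–C1–C2. C17 hangs on C8 and C13 is the only isolated centre, nine in all. Fragile groups are the secondary allylic chloride at C6 (ionisation, transposition to C16, loss of HCl toward C7), the tertiary β-hydroxy lactone with its epimerizable C17, three acetates, and two exocyclic methylenes that can slip into conjugation. The real difficulty is the medium ring with a defined E olefin next to the dense C6–C9 array, not ring A. The key step uses the fact that the C3=C4–C5(=C16) diene and oxygenated C8 are joined through two saturated carbons, C6 and C7. That is the 1,5 pattern left by a [3,3] shift of a C3-allenyl, C8-vinyl cyclohexanol (ring C1–C2–C3–C8–C9–C10 fused to ring A), so the ten-membered ring can be grown from a trans-decalin on which C1, C2, C9, C10 and C13 are already fixed.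

## Logic of the disconnections

**37 ⇒ 36 ⇒ 35.** The three O–acyl bonds at C2, C9 and C13 are cut. Acetates cannot pass the amide bases, hydride and electron-transfer reagents used earlier. One kind of silyl ether on all three oxygens allows a single fluoride deprotection at the end without acid. The demand is that fluoride and acylation spare the C6 chloride, the lactone and the tertiary C8 hydroxyl.

**35 ⇒ 33 ⇒ 31 + 32.** The C8–C17 bond is cut, then the O7–C19 ester bond. Closing the lactone from an ester already on O7 lets the tether fix C8 and C17. The demand is enolate formation without base, because 33 has an acidic C7–H with a β-chloride; a reductive Reformatsky closure answers it.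

**31 ⇒ 30 ⇒ 29 ⇒ 28.** The C6–Cl and C7–O bonds are traced to the C6=C7 bond of 28. Conjugation with the C8 ketone singles this alkene out from four others.

- The ring enforces a 6Z enone, so the epoxide is cis.
- In 37 chlorine and O7 are syn on that frame, so a single anti opening by chloride would give the C6 epimer.
- C6 is therefore inverted twice, by bromide and then by chloride.

The demands are α-face epoxidation and substitution at C6 rather than C16 or C7.

**28 ⇒ 25.** The C6=C7 bond is returned to two C–H bonds. Kinetic enolization at the C7 methylene defines the site.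

**25 ⇒ 22 (key).** The C3–C8 bond is re-formed and C5–C6 cut. The ten-membered ring, its E olefin and the diene all come from a trans-decalin carbinol. The demand on 22 is vinyl and allenyl groups both equatorial and the C8 hydroxyl axial.

**22 ⇒ 17 ⇒ 15 + 16.** The C7–C8 bond is cut. A vinyl metal should approach the C8 ketone of 15 anti to the axial C9–O bond, which places the vinyl group axial (17), the wrong epimer. A [2,3] sulfenate–sulfoxide–sulfenate shuttle erases and resets C8. The demand is that oxygen returns on the α face.

**15 ⇒ 14.** The C3–C4 bond is cut and the O8–C16 bond re-formed, which gives a propargyl enol ether. Ketone and allene then arise in one neutral pericyclic step. An α-ethynyl ketone, which base would isomerize, is avoided. The demand is bond formation on the α face of C3.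

**14 ⇒ 13 ⇒ 12 ⇒ 11 ⇒ 10.** Three O–Si bonds and the carbinol C–H bonds at C13, C2 and C9 are removed. The demands are α-face hydride at C2 and C9, the equatorial alcohol at C13, and α-protonation at C12 so that the C11 methylene stays exocyclic.

**10 ⇒ 8 ⇒ 7 + 4.** C10 is epimerized, then C1–C14 and C10–C11 are cut. One cycloaddition gives both rings, quaternary C1, the C11 methylene and oxygen at C2, C8, C9 and C13. The demands are the correct orientation of the diene and the absolute configuration at C1.

**7 ⇒ 5 + 6; 4 ⇒ 3 ⇒ 1.** The alkoxy group of the quinone is exchanged, and the diene is traced to an allenyl ketone and a commercial alkynol.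

## Other disconnections considered

**Alternative 1:** The cut is C12–C13 of ring A, taking methylenecyclohexanol A2 back to acyclic aldehyde A1. Forward, Me2AlCl activates the aldehyde of A1 and the isopropenyl terminus closes the ring in a carbonyl-ene reaction.

- In favour: ring A, the C11=C20 methylene and the C13 carbinol form in one well-precedented step. A chair transition state should place the new hydroxyl equatorial, which is the C13 configuration of 37. On this point it is better than the chosen plan, which needs a separate thermodynamic reduction (step 8).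
- Against: A1 must already hold the adjacent quaternary C1 and tertiary C10 in open-chain form. A2 carries only one-carbon arms at C2 and C9, so the whole ten-membered ring remains to be built and closed end to end.
- Comparison: mechanistic reliability is equal. Structurally it makes one ring, one bond and one stereocentre, but not the hard ring. Step economy is clearly worse.

**Alternative 2:** The cut is C7–C8 together with the lactone O–C19 bond, taking A4 back to seco keto-aldehyde A3. Forward, SmI2 forms the C7 ketyl, which adds to the C8 ketone, and the C7 alkoxide closes the lactone.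

- In favour: the ring, C7, C8 and the lactone form in one late, convergent step. Ketyl–carbonyl couplings through a samarium-bridged diolate tend to give cis diols, the 7,8 relation needed. A4 carries a C6 oxygen whose single SN2 displacement by chloride gives the 6α-chloride. On this point it is better than the two inversions of steps 16 and 17.
- Against: a ten-membered ring is closed from an open chain, with an entropic and transannular penalty and a need for dilution. The ketyl of A3 has an α-silyloxy group that can be expelled, and the β-keto ester is reducible and epimerizable at C17. Two trigonal centres must choose faces in a flexible chain.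
- Comparison: the chosen plan forms the ring by expansion, with the E geometry fixed by a chair. Alternative 2 sets more stereocentres in its key step but with less control. Step counts are similar only if A3 is short to make, which its quaternary C1 with two long arms makes unlikely.

**Alternative 3:** The cut is C1–C14 and C10–C11 of ring A, taking A6 back to diene 4 and aldehyde-ester A5. Forward, a proline-derived oxazaborolidinium triflimide binds the aldehyde of A5 and 4 adds across C1=C10.

- In favour: it uses the same diene 4 and a catalyst class with strong precedent for α-substituted enals. The E dienophile places the C15 methyl and the C9 aldehyde cis, so the trans C1/C10 relation arises directly. On enantiocontrol and on the ring fusion it is equal or better than steps 4 and 5, where the catalyst is less precedented and C10 must be corrected.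
- Against: A6 holds only ring A with one-carbon stubs at C2 and C9. C3 to C8 must be added stepwise and the large ring closed separately, or ring B annulated before any ring expansion. C13 still needs a stereoselective reduction.
- Comparison: the quinone cycloaddition delivers ring B with C2, C8 and C9 oxygenation in the same step, so the chosen plan is shorter overall.

Key step: step 13

## Route

Step 1
Reactants: 1 pent-4-yn-2-ol
Product: 3 penta-3,4-dien-2-one, via pent-4-yn-2-one 2 (not isolated)
Conditions: CrO3, H2SO4, H2O, acetone, 0 °C; then Et3N (cat.), CH2Cl2, 0 °C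
Reagents that add atoms: none
Why: Chromic acid oxidation gives the β,γ-alkynyl ketone 2, whose propargylic CH2 is acidified by the carbonyl, so a trace of amine moves the triple bond into the conjugated allene (propargyl–allenyl prototropy). The volatile allenone is used at once.

Step 2
Reactants: 3 penta-3,4-dien-2-one
Product: 4 2-(tert-butyldimethylsilyloxy)penta-1,3,4-triene
Conditions: TBSOTf, Et3N, Et2O, −78 → 0 °C
Reagents that add atoms: tert-butyldimethylsilyl triflate, CC(C)(C)[Si](C)(C)OS(=O)(=O)C(F)(F)F
Why: Soft enolization (silyl triflate and amine) removes a methyl proton, not the sp2 allenic hydrogen, and gives the 2-siloxy vinylallene; silyl enol ether formation.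

Step 3
Reactants: 5 2-methoxy-5-methyl-1,4-benzoquinone; 6 prop-2-yn-1-ol
Product: 7 2-methyl-5-(prop-2-ynyloxy)-1,4-benzoquinone
Conditions: TsOH (5 mol%), 4 Å MS, PhMe, 50 °C
Reagents that add atoms: none
Why: Acid-catalysed addition–elimination at the alkoxy-bearing carbon of the vinylogous ester exchanges methoxy for propynyloxy (vinylogous transesterification), driven by removal of methanol. The propynyl group is the later source of C4, C5 and C16.

Step 4
Reactants: 7 2-methyl-5-(prop-2-ynyloxy)-1,4-benzoquinone; 4 2-(tert-butyldimethylsilyloxy)penta-1,3,4-triene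
Product: 8 cis-fused cycloadduct (1β-methyl, 10β-H; 13-TBSO-11(20),12-diene; 8-propynyloxy-3(8)-ene-2,9-dione)
Conditions: TiCl2(O2C20H12) with (R)-1,1'-binaphthalene-2,2'-diolate (10 mol%, from (R)-BINOL and TiCl2(O-i-Pr)2), 4 Å MS, CH2Cl2, −40 °C
Reagents that add atoms: none
Why: Diels–Alder reaction under a chiral chelating Lewis acid. Two-point binding of the alkoxy oxygen and the adjacent carbonyl (future C9) makes the methyl-bearing alkene the dienophile and its methyl-bearing carbon the electrophilic end, so enol-ether terminus C14 bonds to C1 and allene carbon C11 to C10. Suprafacial addition gives the cis fusion, and the ligand sets quaternary C1, the only centre of this step that is kept.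

Step 5
Reactants: 8 cis-fused cycloadduct
Product: 10 trans-fused enedione (10α-H), via potassium C9(10)-dienolate 9 (not isolated)
Conditions: KN(SiMe3)2 (1.0 equiv), THF, −78 °C; AcOH, −78 °C
Reagents that add atoms: none
Why: The very acidic C10–H is removed and the dienolate is protonated kinetically at its α carbon on the face opposite the C15 methyl, which gives the trans ring fusion (deconjugative kinetic protonation). One equivalent of base and a cold quench avoid the equilibration that would move the C11 methylene into conjugation.

Step 6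
Reactants: 10 trans-fused enedione
Product: 11 2β,9β-diol
Conditions: i-Bu2AlH, CH2Cl2, −78 °C; KNaC4H4O6 (aq)
Reagents that add atoms: none
Why: Hydride reaches both carbonyls from the α face, away from the axial C15 methyl (1,2-reduction under steric approach control on a trans-decalin), which gives the 2β (equatorial) and 9β (axial) alcohols. The basic work-up protects the acid-labile enol ethers.

Step 7
Reactants: 11 2β,9β-diol
Product: 12 13-ketone 2β,9β-diol
Conditions: Bu4NF, AcOH, THF, −78 → −20 °C
Reagents that add atoms: none
Why: Fluoride cleaves the silyl dienol ether, and the acetic-acid buffer protonates the dienolate at C12, its α carbon, so the C11=C20 methylene stays out of conjugation (kinetic α-protonation).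

Step 8
Reactants: 12 13-ketone 2β,9β-diol
Product: 13 2β,9β,13α-triol
Conditions: SmI2, H2O, Et3N, THF, 0 °C
Reagents that add atoms: none
Why: Electron-transfer reduction of the dissolving-metal type passes through a carbanion that is protonated to the more stable alcohol. The 13α (equatorial) alcohol avoids the syn-axial contact with the C15 methyl that would burden its epimer; a small hydride would attack from the α face and give that epimer.

Step 9
Reactants: 13 2β,9β,13α-triol
Product: 14 2β,9β,13α-tris(TBS) ether of the 8-propynyl enol ether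
Conditions: TBSOTf, 2,6-lutidine, CH2Cl2, −78 → 0 °C
Reagents that add atoms: tert-butyldimethylsilyl triflate, CC(C)(C)[Si](C)(C)OS(=O)(=O)C(F)(F)F
Why: Silyl triflate with a hindered pyridine also silylates the axial C9 hydroxyl (silyl ether formation). One group on all three oxygens allows a single fluoride deprotection after the chloride is in place.

Step 10
Reactants: 14 tris(TBS) propynyl enol ether
Product: 15 3α-allenyl 8-ketone
Conditions: PhMe, 150 °C (sealed tube)
Reagents that add atoms: none
Why: Propargyl Claisen (Saucy–Marbet) rearrangement: the alkyne terminus bonds to C3 as the O–CH2 bond breaks, which gives the C8 ketone and the C3–C4H=C5=C16H2 allene in one neutral step. The chain passes over the α face because the β face carries the axial C15 methyl and the C9 silyloxy group, so the allenyl group ends equatorial.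

Step 11
Reactants: 15 3α-allenyl 8-ketone; 16 vinylmagnesium bromide
Product: 17 8α-vinyl-8β-ol (C8 epimer of the precursor)
Conditions: CeCl3, THF, −78 °C
Reagents that add atoms: none
Why: The organocerium reagent adds to the enolizable α-allenyl ketone without deprotonation (1,2-addition of a vinylcerium reagent). Attack anti to the axial C9–O bond (Felkin–Anh, axial approach) is expected to place the vinyl group axial, which step 12 corrects; any 8β-vinyl epimer formed is carried along and converges.

Step 12
Reactants: 17 8α-vinyl-8β-ol
Product: 22 8β-vinyl-8α-ol (oxy-Cope precursor), via lithium 8-alkoxide 18 (not isolated), via 8β-benzenesulfenate 19 (not isolated), via allylic sulfoxide 20 (not isolated), via 8α-benzenesulfenate 21 (not isolated)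
Conditions: n-BuLi (1.0 equiv), THF, −78 °C; PhSCl, −78 → 20 °C; then P(OMe)3, MeOH, 50 °C
Reagents that add atoms: none
Why: Mislow–Evans sequence: sulfenate 19 shifts [2,3] to the primary allylic sulfoxide 20, which erases C8. With the thiophile present the reverse shift should return oxygen to C8 on the open α face, anti to the axial C9–O bond, and sulfenate 21 is cleaved to the axial alcohol.

Step 13
Reactants: 22 8β-vinyl-8α-ol (3α-allenyl, 2β,9β,13α-tris(TBS) trans-decalin)
Product: 25 six–ten bicyclic (3E)-3,5(16),11(20)-trien-8-one tris(TBS) ether, via potassium 8-alkoxide 23 (not isolated), via potassium C7(8)-enolate 24 (not isolated)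
Conditions: KH, 18-crown-6, THF, 0 → 20 °C; AcOH, −78 °C
Reagents that add atoms: none
Why: Anionic oxy-Cope rearrangement with an allene as one π component: alkoxide 23 weakens the C3–C8 bond, and the [3,3] shift joins vinyl terminus C6 to the central allene carbon C5 while C3–C8 breaks, so the allene becomes the C3=C4–C5(=C16) diene and C7=C8 the enolate 24. The closest known reaction types are the alkoxide-accelerated expansion of trans-1,2-dialkenylcyclohexanols to (E)-cyclodec-5-enones and allenyl oxy-Cope shifts that give 1,3-dienes. The ten-membered ring is formed by ring expansion, C4 to C7 being inserted between C3 and C8 of ring B, not by end-to-end cyclization, so no dilution is needed. No stereocentre is created, since C3 and C8 become trigonal; the new stereo-element is the C3=C4 geometry, which must be E. The equatorial vinyl and equatorial allenyl groups on the rigid trans-decalin are gauche and can reach each other only through a chair in which C2 and C9 are pseudo-equatorial, which gives the 3E olefin and an enolate whose ring bond is trans. Relief of the syn-axial contact between the C9 oxygen and the C15 methyl, and the change from tertiary alkoxide to enolate, make the step irreversible. The site of the enolate is inherent, and the cold acidic quench gives the C8 ketone without touching C9. The C8 alkoxide and the C9 silyl ether are trans-diaxial, which excludes silyl migration.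

Step 14
Reactants: 25 (3E)-3,5(16),11(20)-trien-8-one
Product: 28 (3E,6Z)-3,5(16),6,11(20)-tetraen-8-one, via lithium C7(8)-enolate 26 (not isolated), via 7-sulfilimine adduct 27 (not isolated)
Conditions: LiN(i-Pr)2, THF, −78 °C; PhS(Cl)=N-t-Bu, −78 °C
Reagents that add atoms: none
Why: Kinetic deprotonation occurs at the C7 methylene, C9 being a hindered methine. The enolate attacks sulfur and adduct 27 loses the sulfenamide by syn elimination at low temperature (Mukaiyama dehydrogenation). The ring holds C5 and C8 on the same side of the new bond, so the 6Z enone is expected.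

Step 15
Reactants: 28 (3E,6Z)-tetraen-8-one
Product: 29 6α,7α-epoxy 8-ketone
Conditions: t-BuOOH, DBU, CH2Cl2, 0 °C
Reagents that add atoms: tert-butyl hydroperoxide, CC(C)(C)OO
Why: Nucleophilic (Weitz–Scheffer) epoxidation touches only the electron-poor C6=C7 bond. The hydroperoxide anion should add to the outward α side of the 6Z enone and close before C6–C7 rotation, which gives the cis epoxide with C7 in its final configuration.

Step 16
Reactants: 29 6α,7α-epoxy 8-ketone
Product: 30 6β-bromo-7α-hydroxy 8-ketone
Conditions: MgBr2·OEt2, Et2O, −30 °C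
Reagents that add atoms: magnesium bromide, [Mg+2].[Br-].[Br-]
Why: The Lewis acid bridges ketone and oxirane oxygens, and bromide opens the allylic C6–O bond from the β face with inversion (epoxide to halohydrin). This is the first of the two inversions at C6.

Step 17
Reactants: 30 6β-bromo-7α-hydroxy 8-ketone
Product: 31 6α-chloro-7α-hydroxy 8-ketone
Conditions: Bu4NCl (1.2 equiv), acetone, 0 → 20 °C
Reagents that add atoms: tetrabutylammonium chloride, CCCC[N+](CCCC)(CCCC)CCCC.[Cl-]
Why: Finkelstein-type SN2 exchange of the secondary allylic bromide is the second inversion and places chlorine 6α, syn to the C7 oxygen. Bromide leaves far faster than chloride, so a small excess of salt should not re-attack the product, and the neutral medium avoids loss of HX.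

Step 18
Reactants: 31 6α-chloro-7α-hydroxy 8-ketone; 32 2-bromopropanoyl bromide
Product: 33 7α-(2-bromopropanoyloxy)-6α-chloro 8-ketone
Conditions: pyridine, CH2Cl2, −20 °C
Reagents that add atoms: none
Why: Acylation of the α-ketol hydroxyl by an acid bromide under mild base (ester formation). The epimers at the bromine-bearing carbon are not separated because that carbon becomes an enolate.

Step 19
Reactants: 33 7α-(2-bromopropanoyloxy)-6α-chloro 8-ketone
Product: 35 tris(TBS) ether of the 6α-chloro-8α-hydroxy lactone, via samarium ester enolate 34 (not isolated)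
Conditions: SmI2 (2.2 equiv), THF, −78 °C; NH4Cl (aq)
Reagents that add atoms: none
Why: Intramolecular Reformatsky reaction promoted by SmI2: at −78 °C the C–Br bond is reduced far faster than the ketone or the allylic chloride, and enolate 34 adds to the C8 ketone. The tether delivers C17 to the C8 face that carries O7, and the medium ring keeps C6 and C9 anti (trans-fused lactone), which fixes 8α-OH. The methyl group should turn away from C9 toward the metal-bridged oxygens, cis to the C8 hydroxyl.

Step 20
Reactants: 35 tris(TBS) ether of the lactone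
Product: 36 2β,9β,13α-triol of the 6α-chloro-8α-hydroxy lactone
Conditions: HF·pyridine, pyridine, THF, 0 → 20 °C
Reagents that add atoms: none
Why: Buffered fluoride cleaves the three secondary silyl ethers (desilylation) under non-basic, weakly acidic conditions that spare the allylic chloride, the lactone and the tertiary alcohol.

Step 21
Reactants: 36 2β,9β,13α-triol
Product: 37 CNP0268873.1 (2β,9β,13α-triacetate)
Conditions: Ac2O, pyridine, DMAP (cat.), CH2Cl2, 0 °C
Reagents that add atoms: acetic anhydride, CC(=O)OC(C)=O
Why: Acetylation of the three secondary hydroxyls. The tertiary, hydrogen-bonded C8 hydroxyl is not acylated under these mild conditions.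

## Compound list

1 | pent-4-yn-2-ol | CC(O)CC#C | starting material
2 | pent-4-yn-2-one | CC(=O)CC#C | intermediate (not isolated)
3 | penta-3,4-dien-2-one | CC(=O)C=C=C | intermediate
4 | 2-(tert-butyldimethylsilyloxy)penta-1,3,4-triene | C=C(O[Si](C)(C)C(C)(C)C)C=C=C | intermediate
5 | 2-methoxy-5-methyl-1,4-benzoquinone | COC1=CC(=O)C(C)=CC1=O | starting material
6 | prop-2-yn-1-ol | C#CCO | starting material
7 | 2-methyl-5-(prop-2-ynyloxy)-1,4-benzoquinone | C#CCOC1=CC(=O)C(C)=CC1=O | intermediate
8 | cis-fused cycloadduct (1β-methyl, 10β-H) | C=C1C=C(O[Si](C)(C)C(C)(C)C)C[C@]2(C)C(=O)C=C(OCC#C)C(=O)[C@H]12 | intermediate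
9 | potassium C9(10)-dienolate of 8 | C=C1C=C(O[Si](C)(C)C(C)(C)C)C[C@]2(C)C(=O)C=C(OCC#C)C([O-])=C12.[K+] | intermediate (not isolated)
10 | trans-fused enedione (1β-methyl, 10α-H) | C=C1C=C(O[Si](C)(C)C(C)(C)C)C[C@]2(C)C(=O)C=C(OCC#C)C(=O)[C@@H]12 | intermediate
11 | 2β,9β-diol (13-silyl dienol ether, 8-propynyl enol ether) | C=C1C=C(O[Si](C)(C)C(C)(C)C)C[C@]2(C)[C@@H](O)C=C(OCC#C)[C@@H](O)[C@@H]12 | intermediate
12 | 13-ketone 2β,9β-diol | C=C1CC(=O)C[C@]2(C)[C@@H](O)C=C(OCC#C)[C@@H](O)[C@@H]12 | intermediate
13 | 2β,9β,13α-triol | C=C1C[C@H](O)C[C@]2(C)[C@@H](O)C=C(OCC#C)[C@@H](O)[C@@H]12 | intermediate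
14 | 2β,9β,13α-tris(TBS) ether, 8-propynyl enol ether | C=C1C[C@H](O[Si](C)(C)C(C)(C)C)C[C@]2(C)[C@@H](O[Si](C)(C)C(C)(C)C)C=C(OCC#C)[C@@H](O[Si](C)(C)C(C)(C)C)[C@@H]12 | intermediate
15 | 3α-allenyl 8-ketone | C=C1C[C@H](O[Si](C)(C)C(C)(C)C)C[C@]2(C)[C@@H](O[Si](C)(C)C(C)(C)C)[C@H](C=C=C)C(=O)[C@@H](O[Si](C)(C)C(C)(C)C)[C@@H]12 | intermediate
16 | vinylmagnesium bromide | C=C[Mg]Br | starting material
17 | 8α-vinyl-8β-ol (8-epi carbinol) | C=C1C[C@H](O[Si](C)(C)C(C)(C)C)C[C@]2(C)[C@@H](O[Si](C)(C)C(C)(C)C)[C@H](C=C=C)[C@](O)(C=C)[C@@H](O[Si](C)(C)C(C)(C)C)[C@@H]12 | intermediate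
18 | lithium 8-alkoxide of 17 | C=C1C[C@H](O[Si](C)(C)C(C)(C)C)C[C@]2(C)[C@@H](O[Si](C)(C)C(C)(C)C)[C@H](C=C=C)[C@]([O-])(C=C)[C@@H](O[Si](C)(C)C(C)(C)C)[C@@H]12.[Li+] | intermediate (not isolated)
19 | 8β-benzenesulfenate | C=C1C[C@H](O[Si](C)(C)C(C)(C)C)C[C@]2(C)[C@@H](O[Si](C)(C)C(C)(C)C)[C@H](C=C=C)[C@](OSc3ccccc3)(C=C)[C@@H](O[Si](C)(C)C(C)(C)C)[C@@H]12 | intermediate (not isolated)
20 | allylic sulfoxide (8(7)-ene, 6-phenylsulfinyl; mixture at sulfur and C7=C8) | C=C1C[C@H](O[Si](C)(C)C(C)(C)C)C[C@]2(C)[C@@H](O[Si](C)(C)C(C)(C)C)[C@H](C=C=C)C(=CCS(=O)c3ccccc3)[C@@H](O[Si](C)(C)C(C)(C)C)[C@@H]12 | intermediate (not isolated)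
21 | 8α-benzenesulfenate | C=C1C[C@H](O[Si](C)(C)C(C)(C)C)C[C@]2(C)[C@@H](O[Si](C)(C)C(C)(C)C)[C@H](C=C=C)[C@@](OSc3ccccc3)(C=C)[C@@H](O[Si](C)(C)C(C)(C)C)[C@@H]12 | intermediate (not isolated)
22 | 8β-vinyl-8α-ol, 3α-allenyl trans-decalin (oxy-Cope precursor) | C=C1C[C@H](O[Si](C)(C)C(C)(C)C)C[C@]2(C)[C@@H](O[Si](C)(C)C(C)(C)C)[C@H](C=C=C)[C@@](O)(C=C)[C@@H](O[Si](C)(C)C(C)(C)C)[C@@H]12 | intermediate
23 | potassium 8-alkoxide of 22 | C=C1C[C@H](O[Si](C)(C)C(C)(C)C)C[C@]2(C)[C@@H](O[Si](C)(C)C(C)(C)C)[C@H](C=C=C)[C@@]([O-])(C=C)[C@@H](O[Si](C)(C)C(C)(C)C)[C@@H]12.[K+] | intermediate (not isolated)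
24 | potassium C7(8)-enolate (C6 and C9 trans) | C=C1C[C@H](O[Si](C)(C)C(C)(C)C)C[C@]2(C)[C@@H](O[Si](C)(C)C(C)(C)C)/C=C/C(=C)C/C=C(\[O-])[C@@H](O[Si](C)(C)C(C)(C)C)[C@@H]12.[K+] | intermediate (not isolated)
25 | six–ten bicyclic (3E)-3,5(16),11(20)-trien-8-one, tris(TBS) ether | C=C1C[C@H](O[Si](C)(C)C(C)(C)C)C[C@]2(C)[C@@H](O[Si](C)(C)C(C)(C)C)/C=C/C(=C)CCC(=O)[C@@H](O[Si](C)(C)C(C)(C)C)[C@@H]12 | intermediate
26 | lithium C7(8)-enolate of 25 | C=C1C[C@H](O[Si](C)(C)C(C)(C)C)C[C@]2(C)[C@@H](O[Si](C)(C)C(C)(C)C)/C=C/C(=C)CC=C([O-])[C@@H](O[Si](C)(C)C(C)(C)C)[C@@H]12.[Li+] | intermediate (not isolated)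
27 | 7-(N-tert-butyl-S-phenylsulfilimine) adduct | C=C1C[C@H](O[Si](C)(C)C(C)(C)C)C[C@]2(C)[C@@H](O[Si](C)(C)C(C)(C)C)/C=C/C(=C)CC(S(=NC(C)(C)C)c3ccccc3)C(=O)[C@@H](O[Si](C)(C)C(C)(C)C)[C@@H]12 | intermediate (not isolated)
28 | (3E,6Z)-3,5(16),6,11(20)-tetraen-8-one | C=C1C[C@H](O[Si](C)(C)C(C)(C)C)C[C@]2(C)[C@@H](O[Si](C)(C)C(C)(C)C)/C=C/C(=C)/C=C\C(=O)[C@@H](O[Si](C)(C)C(C)(C)C)[C@@H]12 | intermediate
29 | 6α,7α-epoxy 8-ketone | C=C1C[C@H](O[Si](C)(C)C(C)(C)C)C[C@]2(C)[C@@H](O[Si](C)(C)C(C)(C)C)/C=C/C(=C)[C@@H]3O[C@@H]3C(=O)[C@@H](O[Si](C)(C)C(C)(C)C)[C@@H]12 | intermediate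
30 | 6β-bromo-7α-hydroxy 8-ketone | C=C1C[C@H](O[Si](C)(C)C(C)(C)C)C[C@]2(C)[C@@H](O[Si](C)(C)C(C)(C)C)/C=C/C(=C)[C@@H](Br)[C@H](O)C(=O)[C@@H](O[Si](C)(C)C(C)(C)C)[C@@H]12 | intermediate
31 | 6α-chloro-7α-hydroxy 8-ketone | C=C1C[C@H](O[Si](C)(C)C(C)(C)C)C[C@]2(C)[C@@H](O[Si](C)(C)C(C)(C)C)/C=C/C(=C)[C@H](Cl)[C@H](O)C(=O)[C@@H](O[Si](C)(C)C(C)(C)C)[C@@H]12 | intermediate
32 | 2-bromopropanoyl bromide | CC(Br)C(=O)Br | starting material
33 | 7α-(2-bromopropanoyloxy)-6α-chloro 8-ketone | C=C1C[C@H](O[Si](C)(C)C(C)(C)C)C[C@]2(C)[C@@H](O[Si](C)(C)C(C)(C)C)/C=C/C(=C)[C@H](Cl)[C@H](OC(=O)C(C)Br)C(=O)[C@@H](O[Si](C)(C)C(C)(C)C)[C@@H]12 | intermediate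
34 | samarium ester enolate of 33 | C=C1C[C@H](O[Si](C)(C)C(C)(C)C)C[C@]2(C)[C@@H](O[Si](C)(C)C(C)(C)C)/C=C/C(=C)[C@H](Cl)[C@H](OC([O-])=CC)C(=O)[C@@H](O[Si](C)(C)C(C)(C)C)[C@@H]12.[Sm+3].[I-].[I-] | intermediate (not isolated)
35 | 6α-chloro-8α-hydroxy-17α-methyl lactone, 2β,9β,13α-tris(TBS) ether | C=C1C[C@H](O[Si](C)(C)C(C)(C)C)C[C@]2(C)[C@@H](O[Si](C)(C)C(C)(C)C)/C=C/C(=C)[C@H](Cl)[C@@H]3OC(=O)[C@H](C)[C@@]3(O)[C@@H](O[Si](C)(C)C(C)(C)C)[C@@H]12 | intermediate
36 | 6α-chloro-8α-hydroxy lactone 2β,9β,13α-triol | C=C1C[C@H](O)C[C@]2(C)[C@@H](O)/C=C/C(=C)[C@H](Cl)[C@@H]3OC(=O)[C@H](C)[C@@]3(O)[C@@H](O)[C@@H]12 | intermediate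
37 | CNP0268873.1 | C=C1C[C@H](OC(C)=O)C[C@]2(C)[C@@H](OC(C)=O)/C=C/C(=C)[C@H](Cl)[C@@H]3OC(=O)[C@H](C)[C@@]3(O)[C@@H](OC(C)=O)[C@@H]12 | target

## Step count and least certain steps

Total: 21 steps. Longest linear sequence: 20 steps (1 to 37 through steps 1, 2 and 4–21); the quinone branch joins at step 4.

**Step 13 (key step).** The naked C8 alkoxide is also a base and a nucleophile. The most likely failure is its addition to the neighbouring allene, or proton transfer that moves the enolate toward C9 before the quench. The fallback sets out from 22: the hydroxyl is silylated (Me3SiCl, imidazole) to the trimethylsilyl ether of 22 F1, which is heated (PhMe, 180 °C) so that the neutral siloxy-Cope shift gives the trimethylsilyl enol ether of 25 F2. Bu4NF with AcOH at −78 °C then rejoins the route at 25.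

**Step 4.** The Lewis acid may trigger stepwise Michael addition of the silyl enol ether to the quinone, or discriminate poorly between the two quinone faces. The fallback sets out from 7 and 4, combined without catalyst (PhMe, 40 °C). The regiochemistry is then set by the alkoxy group alone, and 8 forms together with the enantiomer of 8 F3. Epimerization as in step 5 gives 10 and the enantiomer of 10 F4, which are separated by preparative chromatography on a chiral stationary phase. The route is rejoined at 10.

**Step 12.** Oxygen may return to the β face in the reverse [2,3] shift, or the sulfenyl chloride may attack the allene. The fallback sets out from 15: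

- Corey–Chaykovsky reaction with dimethylsulfoxonium methylide, which adds reversibly and places the new C–C bond equatorial, gives the C8 spiro-epoxide F5.
- Dimethylsulfonium methylide (excess, THF, −10 → 20 °C) opens the oxirane CH2 and eliminates dimethyl sulfide.

This gives the vinyl carbinol, and the route is rejoined at 22.

**Step 15.** The hydroperoxide may attack the β face, or add 1,6 at C16 of the dienone. The fallback sets out from 28 and replaces substrate control by reagent control: La(O-i-Pr)3 with BINOL and Ph3As=O (1:1:1), t-BuOOH, 4 Å MS, THF, with the ligand enantiomer chosen for the α face. It returns at 29 and makes no compound outside the list (F0).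

**Step 16 (with step 17).** Ionisation at allylic C6 may erode the stereospecificity of one of the two inversions, or halide may enter at C16 with allylic transposition. The fallback sets out from 29:

- Acid-catalysed hydrolysis (HClO4 cat., THF–H2O, 0 °C) opens the oxirane at C6 with inversion to the 6β,7α-diol F6.
- SOCl2 and Et3N convert it into the 6β,7α-cyclic sulfite F7.
- LiCl (DMF, 60 °C) opens the sulfite at the allylic carbon with inversion, and water cleaves the sulfite monoester.

The route is rejoined at 31, bypassing 30.

**Step 19.** Electron transfer to the α-oxygenated ketone (loss of the C7 or C9 oxygen) or to the allylic chloride may compete with reduction of the C–Br bond. The fallback sets out from 31: the lithium enolate of phenyl propanoate (2.2 equiv, THF, −78 → 0 °C) first forms the C7 alkoxide. Lithium bridged between O7 and the ketone should direct the second equivalent to the C8 face that leads to the trans-fused lactone, and the C7 alkoxide then displaces phenoxide. The route is rejoined at 35 with no compound outside the list (F0).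

## Further compounds

F1 | step 13 | trimethylsilyl ether of 22 | C=C1C[C@H](O[Si](C)(C)C(C)(C)C)C[C@]2(C)[C@@H](O[Si](C)(C)C(C)(C)C)[C@H](C=C=C)[C@@](O[Si](C)(C)C)(C=C)[C@@H](O[Si](C)(C)C(C)(C)C)[C@@H]12
F2 | step 13 | trimethylsilyl enol ether of 25 (C6 and C9 trans) | C=C1C[C@H](O[Si](C)(C)C(C)(C)C)C[C@]2(C)[C@@H](O[Si](C)(C)C(C)(C)C)/C=C/C(=C)C/C=C(\O[Si](C)(C)C)[C@@H](O[Si](C)(C)C(C)(C)C)[C@@H]12
F3 | step 4 | enantiomer of 8 | C=C1C=C(O[Si](C)(C)C(C)(C)C)C[C@@]2(C)C(=O)C=C(OCC#C)C(=O)[C@@H]12
F4 | step 4 | enantiomer of 10 | C=C1C=C(O[Si](C)(C)C(C)(C)C)C[C@@]2(C)C(=O)C=C(OCC#C)C(=O)[C@H]12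
F5 | step 12 | C8 spiro-epoxide (oxirane oxygen 8α, CH2 8β) | C=C1C[C@H](O[Si](C)(C)C(C)(C)C)C[C@]2(C)[C@@H](O[Si](C)(C)C(C)(C)C)[C@H](C=C=C)[C@@]3(CO3)[C@@H](O[Si](C)(C)C(C)(C)C)[C@@H]12
F0 | step 15 | none | none
F6 | step 16 | 6β,7α-dihydroxy 8-ketone | C=C1C[C@H](O[Si](C)(C)C(C)(C)C)C[C@]2(C)[C@@H](O[Si](C)(C)C(C)(C)C)/C=C/C(=C)[C@@H](O)[C@H](O)C(=O)[C@@H](O[Si](C)(C)C(C)(C)C)[C@@H]12
F7 | step 16 | 6β,7α-cyclic sulfite | C=C1C[C@H](O[Si](C)(C)C(C)(C)C)C[C@]2(C)[C@@H](O[Si](C)(C)C(C)(C)C)/C=C/C(=C)[C@H]3OS(=O)O[C@@H]3C(=O)[C@@H](O[Si](C)(C)C(C)(C)C)[C@@H]12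
F0 | step 19 | none | none
A1 | alternative 1 | acyclic isopropenyl aldehyde | C=C(C)[C@H](CO[Si](C)(C)C(C)(C)C)[C@@](C)(COCc1ccccc1)CC=O
A2 | alternative 1 | ring A 3-methylenecyclohexanol | C=C1C[C@H](O)C[C@](C)(COCc2ccccc2)[C@H]1CO[Si](C)(C)C(C)(C)C
A3 | alternative 2 | seco keto-aldehyde β-keto ester | C=C1C[C@H](OC(C)=O)C[C@](C)([C@@H](OC(C)=O)/C=C/C(=C)[C@@H](O[Si](C)(C)C(C)(C)C)C=O)[C@H]1[C@H](OCOC)C(=O)C(C)C(=O)OC
A4 | alternative 2 | 6-epi-silyloxy lactone (9-methoxymethyl ether, 2,13-diacetate) | C=C1C[C@H](OC(C)=O)C[C@]2(C)[C@@H](OC(C)=O)/C=C/C(=C)[C@@H](O[Si](C)(C)C(C)(C)C)[C@@H]3OC(=O)[C@H](C)[C@@]3(O)[C@@H](OCOC)[C@@H]12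
A5 | alternative 3 | methyl (E)-2-methyl-4-oxobut-2-enoate | COC(=O)/C(C)=C/C=O
A6 | alternative 3 | ring A cycloadduct | C=C1C=C(O[Si](C)(C)C(C)(C)C)C[C@](C)(C(=O)OC)[C@H]1C=O
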